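The route rests on the exo-methylene allylic alcohol of the side chain. The vinylic carbon C3' (bearing =CH2) and the carbinol carbon C2' are both carbonyl-derived electrophiles: the first is the enol triflate of 6-methylhept-5-en-2-one, the second the aldehyde of a triacetyl-protected (3-benzoylphloroglucinyl)acetaldehyde. A ligand-controlled asymmetric Nozaki–Hiyama–Kishi (Ni/Cr) reductive coupling reverses the polarity of the triflate carbon, joins the two halves at C3'–C2' and sets the single (R) stereocentre in one operation, leaving the diaryl ketone and aryl acetates untouched. The aldehyde comes from C-allylation of 2,4,6-trihydroxybenzophenone, acetylation and ozonolysis; mild methanolysis ends the synthesis.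

Key step: step 5

Remark: the sense of induction of the oxazoline–sulfonamide ligand in step 5 is not assumed; both enantiomers are accessible (from D- or L-valinol), and the one that gives Si-face addition to the aldehyde is to be chosen in a test coupling and checked by Mosher ester analysis of 11.

Step 1
Reactants: 1 2,4,6-trihydroxybenzophenone; 2 allyl bromide
Product: 3 3-allyl-2,4,6-trihydroxybenzophenone
Conditions: 2 (1.0 equiv), 10% aq KOH, 0 °C to rt; acidify to pH 3
Reagents that add atoms: none
Why: C-alkylation of the ambident phloroglucinol phenoxide (a vinylogous enolate) should occur at ring carbon C3 because water shields the oxygens by hydrogen bonding, and limiting the bromide restrains a second allylation at the equivalent C5.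

Step 2
Reactants: 3 3-allyl-2,4,6-trihydroxybenzophenone
Product: 4 3-allyl-2,4,6-triacetoxybenzophenone
Conditions: Ac2O (4 equiv), pyridine, DMAP (cat.), CH2Cl2, 0 °C to rt
Reagents that add atoms: acetic anhydride CC(=O)OC(C)=O
Why: DMAP-catalysed acylation should cap all three phenols, including the two hydrogen-bonded ones beside the benzoyl group, which deactivates the ring toward ozone and masks the acidic OH groups for the chromium step.

Step 3
Reactants: 4 3-allyl-2,4,6-triacetoxybenzophenone
Product: 6 2-(2,4,6-triacetoxy-3-benzoylphenyl)acetaldehyde, via secondary ozonide 5 (not isolated)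
Conditions: O3, CH2Cl2, −78 °C (Sudan III end-point); then PPh3, −78 °C to rt; used without storage
Reagents that add atoms: ozone [O-][O+]=O
Why: Ozonolysis (Criegee mechanism) with reductive work-up should cleave only the terminal alkene, because the triacetoxy-benzoyl arene is electron-poor, and deliver the arylacetaldehyde.

Step 4
Reactants: 7 6-methylhept-5-en-2-one
Product: 9 6-methylhepta-1,5-dien-2-yl trifluoromethanesulfonate, via lithium enolate 8 (not isolated)
Conditions: LDA (1.1 equiv), THF, −78 °C; then PhNTf2 (1.05 equiv), −78 °C to 0 °C
Reagents that add atoms: N-phenyl-bis(trifluoromethanesulfonimide) O=S(=O)(N(c1ccccc1)S(=O)(=O)C(F)(F)F)C(F)(F)F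
Why: Kinetic deprotonation of the methyl ketone should give the less substituted terminal enolate, and its O-sulfonylation gives the 1-alken-2-yl triflate (enol triflate formation).

Step 5
Reactants: 6 2-(2,4,6-triacetoxy-3-benzoylphenyl)acetaldehyde; 9 6-methylhepta-1,5-dien-2-yl trifluoromethanesulfonate
Product: 11 3-[(2R)-2-hydroxy-7-methyl-3-methylideneoct-6-en-1-yl]-2,4,6-triacetoxybenzophenone, via alkenylchromium(III) reagent 10 (not isolated)
Conditions: CrCl2 (3 equiv), enantiopure N-[2-(4-isopropyl-4,5-dihydro-1,3-oxazol-2-yl)-6-methylphenyl]methanesulfonamide (3.3 equiv), Et3N (3.3 equiv), THF, rt, 1 h; then NiCl2 (10 mol %), 6 (1 equiv), 9 (1.5 equiv), THF, 0 °C to rt; aqueous ethylenediamine work-up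
Reagents that add atoms: none
Why: Ni(0), formed from NiCl2 by Cr(II), should insert into the C–OTf bond of 9 and transmetalate to Cr(III), giving the nucleophilic alkenylchromium 10 held by the chiral oxazoline–sulfonamide ligand, which adds to the aldehyde carbon of 6 through an ordered, chromium-bound transition state. The closest known reaction type is the asymmetric Nozaki–Hiyama–Kishi coupling of 1-alken-2-yl triflates derived from methyl ketones with α-unbranched aldehydes, which gives 2-substituted allylic alcohols. No ring is closed. The new stereocentre C2' is under reagent control: the ligand enantiomer that directs alkenyl transfer to the Si face of the aldehyde is used, which gives the (R) alcohol. The step needs chemoselectivity for the aldehyde over the diaryl ketone and the three aryl acetates, and it must not enolise the arylacetaldehyde; the weakly basic, aldehyde-selective organochromium reagent should secure both, helped by the two ortho-acetoxy groups that shield the benzophenone carbonyl.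

Step 6
Reactants: 11 3-[(2R)-2-hydroxy-7-methyl-3-methylideneoct-6-en-1-yl]-2,4,6-triacetoxybenzophenone
Product: 12 3-[(2R)-2-hydroxy-7-methyl-3-methylideneoct-6-en-1-yl]-2,4,6-trihydroxybenzophenone
Conditions: K2CO3 (cat.), degassed MeOH, 0 °C to rt; pH 6 phosphate buffer work-up
Reagents that add atoms: none
Why: Base-catalysed methanolysis (transesterification) should remove the three aryl acetates, and any acetate that has migrated to the secondary hydroxyl, without touching the allylic alcohol, the two alkenes or the stereocentre.

Compound list
1 | 2,4,6-trihydroxybenzophenone | O=C(c1ccccc1)c1c(O)cc(O)cc1O | starting material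
2 | allyl bromide (3-bromoprop-1-ene) | C=CCBr | starting material
3 | 3-allyl-2,4,6-trihydroxybenzophenone | C=CCc1c(O)cc(O)c(C(=O)c2ccccc2)c1O | intermediate
4 | 3-allyl-2,4,6-triacetoxybenzophenone | C=CCc1c(OC(C)=O)cc(OC(C)=O)c(C(=O)c2ccccc2)c1OC(C)=O | intermediate
5 | secondary ozonide of 4 (3-arylmethyl-1,2,4-trioxolane, not isolated) | C1(Cc2c(OC(C)=O)cc(OC(C)=O)c(C(=O)c3ccccc3)c2OC(C)=O)OCOO1 | intermediate
6 | 2-(2,4,6-triacetoxy-3-benzoylphenyl)acetaldehyde | O=CCc1c(OC(C)=O)cc(OC(C)=O)c(C(=O)c2ccccc2)c1OC(C)=O | intermediate
7 | 6-methylhept-5-en-2-one | CC(=O)CCC=C(C)C | starting material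
8 | lithium 6-methylhepta-1,5-dien-2-olate (not isolated) | C=C(O[Li])CCC=C(C)C | intermediate
9 | 6-methylhepta-1,5-dien-2-yl trifluoromethanesulfonate | C=C(CCC=C(C)C)OS(=O)(=O)C(F)(F)F | intermediate
10 | (6-methylhepta-1,5-dien-2-yl)chromium(III) reagent, drawn as the dichloride with the chiral ligand and solvent on chromium omitted (not isolated) | C=C(CCC=C(C)C)[Cr](Cl)Cl | intermediate
11 | 3-[(2R)-2-hydroxy-7-methyl-3-methylideneoct-6-en-1-yl]-2,4,6-triacetoxybenzophenone | C=C(CCC=C(C)C)[C@H](O)Cc1c(OC(C)=O)cc(OC(C)=O)c(C(=O)c2ccccc2)c1OC(C)=O | intermediate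
12 | 3-[(2R)-2-hydroxy-7-methyl-3-methylideneoct-6-en-1-yl]-2,4,6-trihydroxybenzophenone | C=C(CCC=C(C)C)[C@H](O)Cc1c(O)cc(O)c(C(=O)c2ccccc2)c1O | target

Total step count: 6. Longest linear sequence: 5 steps (steps 1, 2, 3, 5, 6); step 4 is a one-step side branch.

Steps most likely to fail

Step 5: the alkenyl transfer may show poor facial selectivity, or the aldehyde may be lost to enolisation and the triflate to nickel-mediated homocoupling. The fallback sets out from 6 and 9 and separates bond formation from stereocontrol. A ligand-free Ni/Cr coupling (CrCl2, NiCl2 cat., DMF, rt) would give the racemic alcohol 3-(2-hydroxy-7-methyl-3-methylideneoct-6-en-1-yl)-2,4,6-triacetoxybenzophenone F1. Dess–Martin oxidation (CH2Cl2, NaHCO3) would give the enone 3-(7-methyl-3-methylidene-2-oxooct-6-en-1-yl)-2,4,6-triacetoxybenzophenone F2. Corey–Bakshi–Shibata reduction would then return to the route at 11; (S)-Me-CBS with catecholborane in toluene at −78 °C is expected to be the right enantiomer on the usual model, with the α-branched alkenyl group as the large substituent. The doubly ortho-substituted diaryl ketone should be reduced much more slowly.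

Step 1: over-allylation at the equivalent C5 and competing O-allylation may erode the yield of the mono-C-allyl compound. The fallback sets out from 1 and 2 and moves the allyl group by a sigmatropic shift. Selective O-alkylation of the non-chelated 4-OH (K2CO3, 1 equiv, acetone, reflux) would give 4-(allyloxy)-2,6-dihydroxybenzophenone F3. A thermal aromatic Claisen rearrangement (N,N-diethylaniline, 190 °C) then delivers the allyl group to C3, which is equivalent to C5, and comes back to the route at 3.

Step 3: the arene may be over-oxidised by ozone, or the enolisable arylacetaldehyde may decompose (self-aldol) during isolation. The fallback sets out from 4. Catalytic dihydroxylation (OsO4 cat., NMO, acetone–water) would give the storable racemic diol 3-(2,3-dihydroxypropyl)-2,4,6-triacetoxybenzophenone F4. Glycol cleavage with NaIO4 on silica gel in CH2Cl2, run just before the coupling, comes back to the route at 6.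

Further compounds
F1 | step 5 | racemic 3-(2-hydroxy-7-methyl-3-methylideneoct-6-en-1-yl)-2,4,6-triacetoxybenzophenone | C=C(CCC=C(C)C)C(O)Cc1c(OC(C)=O)cc(OC(C)=O)c(C(=O)c2ccccc2)c1OC(C)=O
F2 | step 5 | 3-(7-methyl-3-methylidene-2-oxooct-6-en-1-yl)-2,4,6-triacetoxybenzophenone | C=C(CCC=C(C)C)C(=O)Cc1c(OC(C)=O)cc(OC(C)=O)c(C(=O)c2ccccc2)c1OC(C)=O
F3 | step 1 | 4-(allyloxy)-2,6-dihydroxybenzophenone | C=CCOc1cc(O)c(C(=O)c2ccccc2)c(O)c1
F4 | step 3 | racemic 3-(2,3-dihydroxypropyl)-2,4,6-triacetoxybenzophenone | OCC(O)Cc1c(OC(C)=O)cc(OC(C)=O)c(C(=O)c2ccccc2)c1OC(C)=O
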